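**Retrosynthetic overview**

- The target is the mono-O-acetate of a 2,5-dihydroxy-3,6-bis(4-hydroxyphenyl)-1,4-benzoquinone. Removing the acetyl group and protecting the outer phenols as benzyl ethers leads back to dihydroxyquinone 13, and from there to its bis(methyl ether) 12.
- The strategy rests on one feature: the acetoxy oxygen on C1 and the hydroxy oxygen on C4 of the central ring sit on the only two hydrogen-bearing carbons of a 2,5-diaryl-1,4-benzoquinone, C1 beta to the C3 carbonyl and C4 beta to the C6 carbonyl. Both C–O bonds are therefore cut together, back to hydroquinone 7 and methanol, and made by anodic oxidation with methoxide capture.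
- Hydroquinone 7 comes from a double Suzuki coupling of bis-MOM-protected 2,5-dibromohydroquinone with 4-(benzyloxy)phenylboronic acid, followed by acetal cleavage.
- No ring is formed in the route: the central six-membered ring is supplied by 1 and the two outer benzene rings by 4.

Key step: step 4

Remark: the two quinone hydroxyls of 13 are equivalent by symmetry, so monoacetylation can give only one constitutional isomer; the target has no stereocentre.

**Step 1**
Reactants: 1 2,5-dibromobenzene-1,4-diol; 2 chloromethyl methyl ether
Product: 3 1,4-dibromo-2,5-bis(methoxymethoxy)benzene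
Conditions: MOMCl (3 equiv), iPr2NEt (4 equiv), CH2Cl2, 0 °C to rt
Reagents that add atoms: chloromethyl methyl ether (2), COCCl
Why: O-alkylation of both acidic bromophenol hydroxyls with the oxocarbenium-type electrophile (MOM ether formation) should mask the hydroquinone so that it neither oxidises nor binds palladium in the coupling.

**Step 2**
Reactants: 3 1,4-dibromo-2,5-bis(methoxymethoxy)benzene; 4 4-(benzyloxy)phenylboronic acid
Product: 5 1,4-bis[4-(benzyloxy)phenyl]-2,5-bis(methoxymethoxy)benzene
Conditions: 4 (2.5 equiv), Pd(PPh3)4 (5 mol %), aq. K2CO3, toluene/EtOH, 90 °C, Ar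
Reagents that add atoms: 4-(benzyloxy)phenylboronic acid (4), OB(O)c1ccc(OCc2ccccc2)cc1
Why: Twofold Suzuki–Miyaura coupling of an aryl dibromide with an electron-rich arylboronic acid fixes the para arrangement of the two aryl groups from the substitution pattern of 1, with no regiochemical question.

**Step 3**
Reactants: 5 1,4-bis[4-(benzyloxy)phenyl]-2,5-bis(methoxymethoxy)benzene; 6 methanol
Product: 7 2,5-bis[4-(benzyloxy)phenyl]benzene-1,4-diol
Conditions: conc. HCl (cat.), MeOH/THF, 55 °C, Ar
Reagents that add atoms: none
Why: Acid-catalysed transacetalisation to methanol removes both MOM groups, while aryl benzyl ethers are inert to dilute HCl at this temperature.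

**Step 4**
Reactants: 7 2,5-bis[4-(benzyloxy)phenyl]benzene-1,4-diol; 6 methanol
Product: 12 2,5-bis[4-(benzyloxy)phenyl]-3,6-dimethoxy-1,4-benzoquinone, via diarylquinone 8 (not isolated), via methoxyhydroquinone 9 (not isolated), via methoxyquinone 10 (not isolated), via dimethoxyhydroquinone 11 (not isolated)
Conditions: undivided cell, graphite anode, small Pt cathode, NaOMe (0.1 M), LiClO4 (0.1 M), MeOH/THF 3:1, constant current 5 mA cm−2, 6–7 F mol−1, rt, Ar; then AcOH
Reagents that add atoms: methanol (6), CO
Why: The hydroquinone dianion gives up two electrons at the anode to form quinone 8, methoxide adds in conjugate fashion to a hydrogen-bearing ring carbon, and tautomerisation gives methoxyhydroquinone 9, which is oxidised more easily than 7 to quinone 10; the same addition at the last CH carbon and a third two-electron oxidation (through 11) complete a six-electron sequence, while the cathode evolves hydrogen and regenerates methoxide. The closest known reaction type is the anodic methoxylation of catechols and hydroquinones in methanol, an alternating electron-transfer and Michael-addition sequence. No ring is closed and no stereocentre is created. Site selectivity follows from the substrate: addition at an aryl-bearing carbon or at a carbonyl is reversible and cannot rearomatise, so only the two CH carbons lead on to product. Chemoselectivity should follow from the low oxidation potential of the hydroquinone anions, far below that of the benzyloxyphenyl ethers, which a low current density respects. The sequence should stop at 12, a doubly vinylogous ester with no CH position left; any partial hydrolysis of a methoxy group by adventitious water is harmless because step 5 cleaves both.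

**Step 5**
Reactants: 12 2,5-bis[4-(benzyloxy)phenyl]-3,6-dimethoxy-1,4-benzoquinone
Product: 13 2,5-bis[4-(benzyloxy)phenyl]-3,6-dihydroxy-1,4-benzoquinone
Conditions: 2 M aq. NaOH, dioxane, 80 °C; then HCl to pH 1
Reagents that add atoms: sodium hydroxide, [Na+].[OH-]
Why: Saponification of the two vinylogous methyl esters by hydroxide addition–elimination at the methoxy-bearing carbons gives the stable dianion of the dihydroxyquinone, which precipitates as 13 on acidification; benzyl ethers are untouched.

**Step 6**
Reactants: 13 2,5-bis[4-(benzyloxy)phenyl]-3,6-dihydroxy-1,4-benzoquinone; 14 acetic anhydride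
Product: 15 2,5-bis[4-(benzyloxy)phenyl]-4-hydroxy-3,6-dioxocyclohexa-1,4-dien-1-yl acetate
Conditions: Et3N (2.2 equiv), Ac2O (1.0 equiv, slow addition), THF, −20 °C; then cold 1 M HCl
Reagents that add atoms: acetic anhydride (14), CC(=O)OC(C)=O
Why: O-acylation of the vinylogous carboxylate should stop at the monoacetate because the dianion of 13 is a markedly stronger nucleophile than the monoanion of 15, so the first acylation outruns the second when one equivalent of anhydride is used.

**Step 7**
Reactants: 15 2,5-bis[4-(benzyloxy)phenyl]-4-hydroxy-3,6-dioxocyclohexa-1,4-dien-1-yl acetate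
Product: 17 2,5-bis(4-hydroxyphenyl)-4-hydroxy-3,6-dioxocyclohexa-1,4-dien-1-yl acetate, via leuco tetrol monoacetate 16 (not isolated)
Conditions: H2 (1 atm), 10% Pd/C, THF/EtOAc, rt; filter under Ar; then air, rt
Reagents that add atoms: none
Why: Catalytic hydrogenolysis cleaves both benzyl ethers and reduces the quinone to 16, in which the acetate is an ordinary aryl ester; air then reoxidises the electron-rich tetrol to the quinone, and any acetyl shift between neighbouring oxygens in 16 is degenerate because both positions lead to the same quinone.

**Compound list**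

1 | 2,5-dibromobenzene-1,4-diol | Oc1cc(Br)c(O)cc1Br | starting material
2 | chloromethyl methyl ether | COCCl | starting material
3 | 1,4-dibromo-2,5-bis(methoxymethoxy)benzene | COCOc1cc(Br)c(OCOC)cc1Br | intermediate
4 | 4-(benzyloxy)phenylboronic acid | OB(O)c1ccc(OCc2ccccc2)cc1 | starting material
5 | 1,4-bis[4-(benzyloxy)phenyl]-2,5-bis(methoxymethoxy)benzene | COCOc1cc(-c2ccc(OCc3ccccc3)cc2)c(OCOC)cc1-c1ccc(OCc2ccccc2)cc1 | intermediate
6 | methanol | CO | starting material
7 | 2,5-bis[4-(benzyloxy)phenyl]benzene-1,4-diol | Oc1cc(-c2ccc(OCc3ccccc3)cc2)c(O)cc1-c1ccc(OCc2ccccc2)cc1 | intermediate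
8 | 2,5-bis[4-(benzyloxy)phenyl]-1,4-benzoquinone | O=C1C=C(c2ccc(OCc3ccccc3)cc2)C(=O)C=C1c1ccc(OCc2ccccc2)cc1 | intermediate
9 | 2,5-bis[4-(benzyloxy)phenyl]-3-methoxybenzene-1,4-diol | COc1c(O)c(-c2ccc(OCc3ccccc3)cc2)cc(O)c1-c1ccc(OCc2ccccc2)cc1 | intermediate
10 | 2,5-bis[4-(benzyloxy)phenyl]-3-methoxy-1,4-benzoquinone | COC1=C(c2ccc(OCc3ccccc3)cc2)C(=O)C=C(c2ccc(OCc3ccccc3)cc2)C1=O | intermediate
11 | 2,5-bis[4-(benzyloxy)phenyl]-3,6-dimethoxybenzene-1,4-diol | COc1c(O)c(-c2ccc(OCc3ccccc3)cc2)c(OC)c(O)c1-c1ccc(OCc2ccccc2)cc1 | intermediate
12 | 2,5-bis[4-(benzyloxy)phenyl]-3,6-dimethoxy-1,4-benzoquinone | COC1=C(c2ccc(OCc3ccccc3)cc2)C(=O)C(OC)=C(c2ccc(OCc3ccccc3)cc2)C1=O | intermediate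
13 | 2,5-bis[4-(benzyloxy)phenyl]-3,6-dihydroxy-1,4-benzoquinone | OC1=C(c2ccc(OCc3ccccc3)cc2)C(=O)C(O)=C(c2ccc(OCc3ccccc3)cc2)C1=O | intermediate
14 | acetic anhydride | CC(=O)OC(C)=O | starting material
15 | 2,5-bis[4-(benzyloxy)phenyl]-4-hydroxy-3,6-dioxocyclohexa-1,4-dien-1-yl acetate | CC(=O)OC1=C(c2ccc(OCc3ccccc3)cc2)C(=O)C(O)=C(c2ccc(OCc3ccccc3)cc2)C1=O | intermediate
16 | 2,4,5-trihydroxy-3,6-bis(4-hydroxyphenyl)phenyl acetate (leuco tetrol monoacetate) | CC(=O)Oc1c(-c2ccc(O)cc2)c(O)c(O)c(-c2ccc(O)cc2)c1O | intermediate
17 | 2,5-bis(4-hydroxyphenyl)-4-hydroxy-3,6-dioxocyclohexa-1,4-dien-1-yl acetate | CC(=O)OC1=C(c2ccc(O)cc2)C(=O)C(O)=C(c2ccc(O)cc2)C1=O | target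

**Step count**

Total steps: 7. Longest linear sequence: 7 steps (1 → 3 → 5 → 7 → 12 → 13 → 15 → 17).

**Steps most likely to fail, with fallbacks**

1. Step 4 (anodic double methoxylation). The second methoxide addition may stall at the monomethoxy stage. The anode may foul through coupling of semiquinone radicals. In the undivided cell the quinones may shuttle to the cathode and waste charge. Fallback: build the oxygenated quinone before the aryl groups are attached. The fallback sets out from boronic acid 4. Commercial tetrabromo-1,4-benzoquinone F1 is treated with NaOMe in methanol, where twofold addition–elimination should give 2,5-dibromo-3,6-dimethoxy-1,4-benzoquinone F2. A double Suzuki–Miyaura coupling of F2 with 4 (Pd(PPh3)4, K2CO3, dioxane, 90 °C) then comes back to the route at 12.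

2. Step 6 (monoacetylation). Acetylation may run on to the diacetate, acetyl groups may scramble between molecules, and the vinylogous anhydride may hydrolyse during work-up. Fallback: acylate fully and then remove one acetyl group. The fallback sets out from 13, which with excess acetic anhydride and pyridine should give 2,5-bis[4-(benzyloxy)phenyl]-3,6-dioxocyclohexa-1,4-diene-1,4-diyl diacetate F3. Stirring F3 with NaHCO3 (2 equiv) in THF/water at 0 °C should cleave one acetate only, because the resulting hydroxyquinone anion makes the second acetate a much poorer acyl donor. Cold acidification then comes back to the route at 15.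

3. Step 7 (hydrogenolysis and reoxidation). The acetyl group may be lost by solvolysis while the compound cycles through the hydroquinone state and the hydrogen peroxide formed on aeration. Debenzylation may be slow if the catalyst is poisoned. Fallback: a non-reductive debenzylation that never leaves the quinone oxidation level. The fallback sets out from 15, which is treated with BCl3 and pentamethylbenzene as benzyl-cation scavenger in CH2Cl2 at −78 °C; aryl benzyl ethers should be cleaved while the ester survives. Aqueous work-up then comes back to the route directly at 17.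

**Further compounds**

F1 | step 4 | tetrabromo-1,4-benzoquinone | O=C1C(Br)=C(Br)C(=O)C(Br)=C1Br
F2 | step 4 | 2,5-dibromo-3,6-dimethoxy-1,4-benzoquinone | COC1=C(Br)C(=O)C(OC)=C(Br)C1=O
F3 | step 6 | 2,5-bis[4-(benzyloxy)phenyl]-3,6-dioxocyclohexa-1,4-diene-1,4-diyl diacetate | CC(=O)OC1=C(c2ccc(OCc3ccccc3)cc2)C(=O)C(OC(C)=O)=C(c2ccc(OCc3ccccc3)cc2)C1=O
F0 | step 7 | none | none
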